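## The problem

The target (38) is a C32 adduct of a guaianolide and a eudesmanolide (biogenetic numbering, eudesmane half primed). C1 and C3 of the guaiane five-membered ring are bonded to C13′ and C11′ of the eudesmane lactone, so C1–C5 with C11′/C13′ form a norbornene. C2 is its one-carbon bridge and carries the acetoxy group syn to C4=C5, C1 is quaternary and C11′ is a spiro centre. The eudesmane half is a 1′-hydroxyalantolactone skeleton: ring A holds the C1′ carbinol, the C4′ methyl and the quaternary C10′, and ring B holds the C5′=C6′ alkene and a cis lactone at C7′/C8′. The guaiane half has a trans 12,8-lactone and the C10 methyl on the seven-membered ring. Of the twelve stereocentres, C1, C3 and C11′ arise only in the union and are controlled solely by the faces of the two partners: the C10 methyl and the C2 acetoxy group mark the diene face, the convex side of the cis lactone the dienophile face. Within the eudesmane half C10′ is the hub, because its axial methyl later directs C7′ and C8′, and it must be set cis to the C4′ methyl. The sensitive groups are two lactones (one an α-methylene lactone until the end), a secondary acetate, β,γ-unsaturated ketones that can slip into conjugation, an allylsilane that can protodesilylate, and a 5-acetoxycyclopentadiene that isomerises by 1,5-hydrogen shift. The union must therefore be mild and last. The feature that makes the key step possible is the array C1′(OH)–C10′(quaternary)–C5′=C6′ in ring A. It is a homoallylic alcohol, the retron of an allylsilane (silicon on C6′, alkene C5′=C10′) adding through C10′ to a C1′ aldehyde.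

## Retrosynthesis

**Union.** Cutting C1–C13′ and C3–C11′ of 38 gives the eudesmanolide 22 and the acetoxy diene 37. This is the only cut that removes three stereocentres and the spiro centre at once and leaves two halves of equal size. Any cut inside the bridge would force one half to be grown linearly on the other. The forward Diels–Alder reaction must be endo for the lactone carbonyl, must join the hindered C1 to the CH2 terminus, and must use the diene face opposite the C10 methyl and the acetoxy group.

**Lactone of 22.** The methylene group is removed (21, 19), then the lactone is opened at O–C12′ and C7′–C11′, back through 18 and 16 to the silyl ether 14 of ketone 13. A ketone at C8′ is preferred to a preformed carbinol because the axial C14′ methyl can then control both new centres. Ketone 13 has only three stereocentres.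

**Ring A (key step).** Cutting C1′–C10′ of 13 gives the allylsilane aldehyde 12. The neighbouring cut C5′–C10′ (an enolate annulation) would have to alkylate a fully substituted carbon. Here the fully substituted carbon is the nucleophile, and loss of silicon fixes the alkene at C5′=C6′ without a choice of proton. The forward reaction needs attack anti to silicon with the C4′ methyl cis to C14′, so 12 must carry the matched (4′R,6′S) pair.

**Matching C4′ and C6′.** Compound 12 comes from alcohol 11, and 11 from the β-silyl spiro enone 10 by reductive C5′–O cleavage. Enone 10 comes from spirodienone 9 by conjugate silylation, and 9 from phenol 8 by oxidative dearomatisation. Birch reduction of an arylsilane would reach the same ring, but its protonation at C6′ is blind to C4′. In the spiro route C4′ sets the spiro centre C5′, C5′ sets C6′, and C5′ is then erased. Phenol 8 has one stereocentre.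

**Side chain.** Phenol 8 is reached from ester 3 through aldehyde 4, alkene 5 and alcohol 7 (one-carbon homologation, debenzylation). Ester 3 is cut at the aryl–C4′ bond to boronic acid 1 and ethyl crotonate 2, with the stereocentre set by catalysis.

**Diene 37.** The C3=C4 alkene is traced to the tertiary alcohol in 36, the acetate to alcohol 35, and the C2 carbinol to the enone 34. The diene is thus unveiled by a single elimination after the C2 configuration has been set by a reagent.

**Seven-membered ring.** The lactone of 34 is traced to the isopropenyl carbinol 32 via triol 33. Cutting C7–C8 of 32 (carbonyl-ene) gives the prenyl aldehyde 31. This cut forms the ring, both lactone stereocentres and the C11–C13 unit together, which a Nazarov route from a preformed cycloheptene would not.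

**Five-membered ring.** Compound 31 comes from the allyl enone 30 by metathesis. Enone 30 comes from the vinylogous ester 28 (allyl addition and transposition), and 28 from 27 and 26 by enolate methylation and hydroxylation. Acetal 26 is cut at C1–C10 to cyclopentane-1,3-dione 23 and crotonaldehyde 24.

## Roads not taken

**Alternative 1:** The cut is the C1–C5 bond of the guaiane half, so that both halves descend from one eudesmane skeleton. Forward, a C1 sulfonate on a trans-lactone eudesmane substrate ionises with participation of the C5=C6 π bond. C5 moves from C10 to C1 and the C10 cation loses a proton to give the triene A1. The merit is economy: a relative of 13 could feed both halves. In this respect the road is better than the chosen one, which needs an unrelated eleven-step branch. Its weak points are these: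
- A1 has its alkenes at 1(10) and 5 and no oxygen at C2, so the 1(5),3-diene and a configured C2 acetoxy group remain to be installed.
- The C10 stereocentre is erased and must be reset.
- The guaiane half needs a trans lactone and the eudesmane half a cis one, so the two lines part early.

The chosen plan sets against the shared intermediate a C2 oxygen present from the first step of its branch (a dione carbonyl) and a C10 centre set once by catalysis and never touched.

**Alternative 2:** The cut is C4–C5 of the guaiane five-membered ring. Forward, acid promotes the conrotatory closure of a cross-conjugated dienone whose one arm is the cycloheptene C1=C5 bond. The oxyallyl cation loses a proton to leave the carbonyl at C2 and the alkene at C1=C5, giving A2. This delivers the same 2-oxo-1(5)-ene array that the chosen route reaches at 34. It does so by a reaction with more precedent than a seven-membered ene closure, and here it is as good or better. Its weak points are these: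
- The seven-membered ring with three stereocentres and the trans lactone must be built first.
- Strong acid meets a lactone.
- A2 lacks C13.
- C3=C4 must still be introduced next to a configured C2.

The chosen plan starts from the five-membered ring as bought and closes the seven-membered ring with C11–C13 already attached. It carries the C4 hydroxyl from step 19, so that one elimination gives the diene.

**Alternative 3:** The cut is the C2–C3 bond of the norbornene, read backwards as expansion of the one-carbon bridge to the keto bridge of a bicyclo[2.2.2]octenone made from a dearomatised phenol and the eudesmanolide. Forward, methoxide (or methanol with AgBF4) adds to the bridge ketone of the α-bromo ketone. C3 migrates to C2 with inversion and the bridge contracts to a carbon bearing a methyl ester syn to C4=C5, giving A3. This road never handles the labile diene 37. It also fixes C2 by a stereospecific shift and not by a facial preference that runs against the electronic bias of 5-oxygenated cyclopentadienes. In both respects it is better than the chosen plan. Its weak points are these: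
- The ester carbon must be degraded to an acetoxy group on a hindered bridge.
- C13 is still missing.
- The eudesmanolide is committed early and carried through a long linear sequence.

The chosen plan sets against this its convergence (longest line 17 steps), a last step that forms both bonds and three stereocentres with nothing left to adjust, and the in-situ trapping fallback at step 27.

Key step: step 10

Remarks on the chemistry: In names of single halves the primes are dropped. Compounds 27–36 are carried as mixtures at C4 (26–29 also at the acetal carbon); both centres are destroyed later. A dimethylphenylsilyl group is used on C6′ as the spectator silyl group. The absolute configuration follows the target as drawn, and the catalyst enantiomers are chosen for it.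

## Route

Step 1
Reactants: 1 [4-(benzyloxy)-2-methylphenyl]boronic acid; 2 ethyl (E)-but-2-enoate
Product: 3 ethyl (3R)-3-[4-(benzyloxy)-2-methylphenyl]butanoate
Conditions: Rh(acac)(C2H4)2 (3 mol %), (S)-BINAP, dioxane/H2O 10:1, 100 °C
Reagents that add atoms: none
Why: Rhodium-catalysed asymmetric conjugate addition of an arylboronic acid to an E-enoate (Hayashi–Miyaura); with (S)-BINAP the aryl group should be delivered to the 2-si face of the crotonate, which sets C4′ as R.

Step 2
Reactants: 3 ethyl (3R)-3-[4-(benzyloxy)-2-methylphenyl]butanoate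
Product: 4 (3R)-3-[4-(benzyloxy)-2-methylphenyl]butanal
Conditions: i-Bu2AlH, CH2Cl2, −78 °C; Rochelle salt
Reagents that add atoms: none
Why: Partial reduction of an ester through the aluminium hemiacetal, which is stable at low temperature; the stereocentre is β to the carbonyl and cannot epimerise.

Step 3
Reactants: 4 (3R)-3-[4-(benzyloxy)-2-methylphenyl]butanal
Product: 5 4-(benzyloxy)-2-methyl-1-[(2R)-pent-4-en-2-yl]benzene
Conditions: Ph3PCH3Br, KOt-Bu, THF, 0 °C to rt
Reagents that add atoms: methyltriphenylphosphonium bromide, C[P+](c1ccccc1)(c1ccccc1)c1ccccc1.[Br-]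
Why: Wittig methylenation with a non-stabilised ylide adds the carbon that becomes C1′.

Step 4
Reactants: 5 4-(benzyloxy)-2-methyl-1-[(2R)-pent-4-en-2-yl]benzene
Product: 7 (4R)-4-[4-(benzyloxy)-2-methylphenyl]pentan-1-ol, via B-alkyl-9-BBN adduct 6 (not isolated)
Conditions: 9-BBN, THF, 0 °C to rt; then NaOH, H2O2
Reagents that add atoms: hydrogen peroxide, OO
Why: Anti-Markovnikov hydroboration–oxidation of a terminal alkene places the hydroxyl on C1′.

Step 5
Reactants: 7 (4R)-4-[4-(benzyloxy)-2-methylphenyl]pentan-1-ol
Product: 8 4-[(2R)-5-hydroxypentan-2-yl]-3-methylphenol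
Conditions: H2 (1 atm), Pd/C, EtOAc, rt
Reagents that add atoms: none
Why: Hydrogenolysis of the benzyl ether frees the para-phenol needed for dearomatisation; no alkene remains to be reduced.

Step 6
Reactants: 8 4-[(2R)-5-hydroxypentan-2-yl]-3-methylphenol
Product: 9 (5R,6S)-5,7-dimethyl-1-oxaspiro[5.5]undeca-7,10-dien-9-one
Conditions: PhI(OAc)2, (CF3)2CHOH/CH2Cl2, 0 °C
Reagents that add atoms: none
Why: Oxidative dearomatisation of a para-alkylphenol by trivalent iodine with capture of the ipso carbon C5′ by the tethered hydroxyl (spiroetherification). The benzylic C4′–H eclipses the ortho methyl (A(1,3) strain), so the chain and its oxygen add to one face with C15′ on the other, and the spiro centre forms with the C4′ methyl beside the unsubstituted C6′ arm.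

Step 7
Reactants: 9 (5R,6S)-5,7-dimethyl-1-oxaspiro[5.5]undeca-7,10-dien-9-one
Product: 10 (5R,6R,11S)-11-[dimethyl(phenyl)silyl]-5,7-dimethyl-1-oxaspiro[5.5]undec-7-en-9-one
Conditions: PhMe2Si–Bpin, CuCl (5 mol %), IMes·HCl, NaOt-Bu, MeOH, THF, 0 °C
Reagents that add atoms: 2-[dimethyl(phenyl)silyl]-4,4,5,5-tetramethyl-1,3,2-dioxaborolane, C[Si](C)(c1ccccc1)B1OC(C)(C)C(C)(C)O1
Why: Copper-catalysed conjugate silylation of a cross-conjugated dienone, which should occur at the unsubstituted β-carbon C6′ and not at the methyl-bearing C10′. Silicon enters anti to C4′ and its methyl, syn to the ring oxygen, which makes C6′ S and matches it to C4′.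

Step 8
Reactants: 10 (5R,6R,11S)-11-[dimethyl(phenyl)silyl]-5,7-dimethyl-1-oxaspiro[5.5]undec-7-en-9-one
Product: 11 (5S)-5-[dimethyl(phenyl)silyl]-4-[(2R)-5-hydroxypentan-2-yl]-3-methylcyclohex-3-en-1-one
Conditions: SmI2 (2.5 equiv), MeOH, THF, −78 °C
Reagents that add atoms: none
Why: SmI2 reduction of a γ-alkoxy enone: the β-carbanion at C10′ expels the C5′ alkoxide and the dienolate is protonated at the α-carbon C9′, giving the β,γ-unsaturated ketone with the C5′=C10′ alkene. The spiro centre disappears after it has passed its information to C6′.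

Step 9
Reactants: 11 (5S)-5-[dimethyl(phenyl)silyl]-4-[(2R)-5-hydroxypentan-2-yl]-3-methylcyclohex-3-en-1-one
Product: 12 (4R)-4-{(6S)-6-[dimethyl(phenyl)silyl]-2-methyl-4-oxocyclohex-1-en-1-yl}pentanal
Conditions: Dess–Martin periodinane, NaHCO3, CH2Cl2, 0 °C
Reagents that add atoms: none
Why: Buffered Dess–Martin oxidation of the primary alcohol; the neutral conditions should leave the allylsilane and the β,γ-alkene in place.

Step 10
Reactants: 12 (4R)-4-{(6S)-6-[dimethyl(phenyl)silyl]-2-methyl-4-oxocyclohex-1-en-1-yl}pentanal
Product: 13 (1S,4R,10S)-1-hydroxyeudesm-5-en-8-one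
Conditions: TiCl4 (1.1 equiv), CH2Cl2, −78 °C, short contact; aq. NaHCO3
Reagents that add atoms: none
Why: Intramolecular Hosomi–Sakurai allylation. TiCl4 binds the C1′ aldehyde, C10′ (the γ-carbon of the C6′ allylsilane) attacks it anti to the C6′–Si bond, and the β-silyl cation at C5′ collapses by loss of silicon, so the alkene can appear only at C5′=C6′. The closest known reactions are Lewis-acid cyclisations of ring allylsilanes onto tethered aldehydes and enones that create quaternary ring-fusion carbons. Ring A closes as a six-membered chair, exo at the carbonyl with both allyl carbons C5′ and C10′ inside the new ring. C10′ is set by the C6′ silyl centre, since attack anti to silicon leaves the C14′ methyl on the face silicon occupied; C1′ is set by the chair, in which the titanium-bound oxygen is equatorial and so cis to the axial C14′ methyl. The step needs the C4′ methyl axial on the forming ring, on the silicon face, so that it ends cis to C14′; this is secured by the (4′R,6′S) pair built in steps 6 and 7, and the sp2 carbon C5′ between the two groups splays them apart. The free C8′ ketone is a spectator because no ring of workable size links C10′ to C8′, and low temperature keeps the β,γ-alkene out of conjugation.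

Step 11
Reactants: 13 (1S,4R,10S)-1-hydroxyeudesm-5-en-8-one
Product: 14 (1S,4R,10S)-1-[(tert-butyldimethylsilyl)oxy]eudesm-5-en-8-one
Conditions: TBSOTf, 2,6-lutidine, CH2Cl2, −78 °C
Reagents that add atoms: tert-butyldimethylsilyl trifluoromethanesulfonate, CC(C)(C)[Si](C)(C)OS(=O)(=O)C(F)(F)F
Why: Silyl triflate silylation of a hindered secondary alcohol; at −78 °C with 2,6-lutidine the ketone should not be enolised.

Step 12
Reactants: 14 (1S,4R,10S)-1-[(tert-butyldimethylsilyl)oxy]eudesm-5-en-8-one
Product: 16 ethyl (1S,4R,7R,10S)-1-[(tert-butyldimethylsilyl)oxy]-8-oxo-13-noreudesm-5-en-12-oate, via C7 epimer 15 (not isolated)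
Conditions: LiN(i-Pr)2, THF, −78 °C; BrCH2CO2Et, DMPU; then LiN(i-Pr)2, −78 °C; AcOH, −78 °C
Reagents that add atoms: ethyl bromoacetate, CCOC(=O)CBr
Why: Kinetic deprotonation at the doubly activated C7′ gives the linear dienolate, which alkylates at its α-carbon on the face anti to the axial C14′ methyl. Re-deprotonation and kinetic α-protonation from that same face then turn the side chain equatorial and cis to C14′, without letting the alkene move into conjugation.

Step 13
Reactants: 16 ethyl (1S,4R,7R,10S)-1-[(tert-butyldimethylsilyl)oxy]-8-oxo-13-noreudesm-5-en-12-oate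
Product: 18 (1S,4R,7R,8S,10S)-1-[(tert-butyldimethylsilyl)oxy]-13-noreudesm-5-en-12,8-olide, via hydroxy ester 17 (not isolated)
Conditions: LiBH(s-Bu)3, THF, −78 °C to rt
Reagents that add atoms: none
Why: The bulky hydride attacks C8′ equatorially, away from the 1,3-diaxial C14′ methyl; the axial alkoxide is cis to the C7′ side chain and closes the cis γ-lactone with loss of ethoxide.

Step 14
Reactants: 18 (1S,4R,7R,8S,10S)-1-[(tert-butyldimethylsilyl)oxy]-13-noreudesm-5-en-12,8-olide
Product: 19 (1S,4R,7S,8S,10S,11R)-13-(dimethylamino)-1-[(tert-butyldimethylsilyl)oxy]eudesm-5-en-12,8-olide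
Conditions: LiN(i-Pr)2, THF, −78 °C; CH2=NMe2+ I−
Reagents that add atoms: N,N-dimethylmethyleneiminium iodide, C=[N+](C)C.[I-]
Why: Mannich reaction of the lactone enolate with the iminium salt on the convex face; the new centre at C11′ is removed in the next step.

Step 15
Reactants: 19 (1S,4R,7S,8S,10S,11R)-13-(dimethylamino)-1-[(tert-butyldimethylsilyl)oxy]eudesm-5-en-12,8-olide
Product: 21 (1S,4R,7S,8S,10S)-1-[(tert-butyldimethylsilyl)oxy]eudesma-5,11(13)-dien-12,8-olide, via ammonium iodide 20 (not isolated)
Conditions: MeI, MeOH, rt; then NaHCO3, CH2Cl2/H2O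
Reagents that add atoms: none
Why: Quaternisation followed by base-induced β-elimination of trimethylamine is the standard way to an α-methylene lactone.

Step 16
Reactants: 21 (1S,4R,7S,8S,10S)-1-[(tert-butyldimethylsilyl)oxy]eudesma-5,11(13)-dien-12,8-olide
Product: 22 (1S,4R,7S,8S,10S)-1-hydroxyeudesma-5,11(13)-dien-12,8-olide
Conditions: HF·pyridine, THF, 0 °C to rt
Reagents that add atoms: none
Why: Acidic fluoride desilylation avoids the basic conditions under which the α-methylene lactone would take up nucleophiles.

Step 17
Reactants: 23 cyclopentane-1,3-dione; 24 (E)-but-2-enal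
Product: 26 (4R)-2-methoxy-4-methyl-3,4,6,7-tetrahydrocyclopenta[b]pyran-5(2H)-one, via lactol 25 (not isolated)
Conditions: (S)-α,α-diphenylprolinol trimethylsilyl ether (10 mol %), PhCO2H (cat.), CH2Cl2, rt; then MeOH, camphorsulfonic acid (cat.)
Reagents that add atoms: methanol, CO
Why: Iminium-catalysed Michael addition of a cyclic 1,3-dione to an enal: the dione adds to the β-carbon face remote from the diarylsilyloxymethyl group, setting C10 as R. The methyl acetal locks the adduct as a cyclic vinylogous ester and masks the C8 aldehyde.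

Step 18
Reactants: 26 (4R)-2-methoxy-4-methyl-3,4,6,7-tetrahydrocyclopenta[b]pyran-5(2H)-one
Product: 27 (4R)-2-methoxy-4,6-dimethyl-3,4,6,7-tetrahydrocyclopenta[b]pyran-5(2H)-one
Conditions: LiN(i-Pr)2, THF, −78 °C; MeI
Reagents that add atoms: iodomethane, CI
Why: Kinetic α′-deprotonation of a vinylogous ester and methylation (Stork–Danheiser alkylation) brings in C15 on C4.

Step 19
Reactants: 27 (4R)-2-methoxy-4,6-dimethyl-3,4,6,7-tetrahydrocyclopenta[b]pyran-5(2H)-one
Product: 28 (4R)-6-hydroxy-2-methoxy-4,6-dimethyl-3,4,6,7-tetrahydrocyclopenta[b]pyran-5(2H)-one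
Conditions: LiN(i-Pr)2, THF, −78 °C; 3-phenyl-2-(phenylsulfonyl)oxaziridine
Reagents that add atoms: 3-phenyl-2-(phenylsulfonyl)oxaziridine, O=S(=O)(c1ccccc1)N1OC1c1ccccc1
Why: Enolate hydroxylation with the Davis oxaziridine places the leaving group for the later C3=C4 alkene on C4; its configuration is immaterial.

Step 20
Reactants: 28 (4R)-6-hydroxy-2-methoxy-4,6-dimethyl-3,4,6,7-tetrahydrocyclopenta[b]pyran-5(2H)-one
Product: 30 4-hydroxy-4-methyl-2-[(2R)-4-oxobutan-2-yl]-3-(prop-2-en-1-yl)cyclopent-2-en-1-one, via tertiary alcohol adduct 29 (not isolated)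
Conditions: CH2=CHCH2MgBr (3 equiv), THF, −78 to 0 °C; then 1 M HCl, THF, rt
Reagents that add atoms: allylmagnesium bromide, C=CC[Mg]Br; water, O
Why: Stork–Danheiser transposition: allyl adds to the C5 carbonyl (one equivalent is spent on the tertiary hydroxyl). Acid then ionises the new carbinol, water adds at C2, and the cyclic acetal falls apart to give the C2 ketone, the C1=C5 alkene and the free C8 aldehyde.

Step 21
Reactants: 30 4-hydroxy-4-methyl-2-[(2R)-4-oxobutan-2-yl]-3-(prop-2-en-1-yl)cyclopent-2-en-1-one
Product: 31 4-hydroxy-4-methyl-3-(3-methylbut-2-en-1-yl)-2-[(2R)-4-oxobutan-2-yl]cyclopent-2-en-1-one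
Conditions: 2-methyl-2-butene (solvent), second-generation Grubbs catalyst (5 mol %), 40 °C
Reagents that add atoms: 2-methyl-2-butene, CC=C(C)C
Why: Cross-metathesis of a terminal alkene with 2-methyl-2-butene gives the prenyl group; the tetrasubstituted enone alkene and the trisubstituted product are inert.

Step 22
Reactants: 31 4-hydroxy-4-methyl-3-(3-methylbut-2-en-1-yl)-2-[(2R)-4-oxobutan-2-yl]cyclopent-2-en-1-one
Product: 32 (7S,8R,10R)-4,8-dihydroxyguaia-1(5),11(13)-dien-2-one
Conditions: Me2AlCl (3 equiv), CH2Cl2, −78 to −20 °C
Reagents that add atoms: none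
Why: Lewis-acid-promoted intramolecular carbonyl-ene reaction of the citronellal-to-isopulegol type: C7 attacks the C8 aldehyde and a methyl hydrogen passes to oxygen, closing the seven-membered ring across the cis cyclopentene. In the chair-like transition state the hydroxyl and the isopropenyl group are trans-diequatorial, while the C10 methyl is pseudo-axial to avoid A(1,2) strain with the C2 carbonyl. This should place C8–O trans and C7–C11 cis to the methyl.

Step 23
Reactants: 32 (7S,8R,10R)-4,8-dihydroxyguaia-1(5),11(13)-dien-2-one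
Product: 33 (7S,8R,10R)-4,8,12-trihydroxyguaia-1(5),11(13)-dien-2-one
Conditions: SeO2 (cat.), t-BuOOH, CH2Cl2, rt
Reagents that add atoms: tert-butyl hydroperoxide, CC(C)(C)OO
Why: Allylic oxidation of an isopropenyl methyl group by SeO2, as is known for isopulegol; the electron-rich 1,1-disubstituted alkene reacts in preference to the enone.

Step 24
Reactants: 33 (7S,8R,10R)-4,8,12-trihydroxyguaia-1(5),11(13)-dien-2-one
Product: 34 (7S,8R,10R)-4-hydroxy-2-oxoguaia-1(5),11(13)-dien-12,8-olide
Conditions: TEMPO (cat.), PhI(OAc)2, CH2Cl2, rt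
Reagents that add atoms: none
Why: Oxidative lactonisation of a 1,4-diol: the primary allylic alcohol is oxidised first, the enal is captured by the C8 hydroxyl as a lactol, and the lactol is oxidised to the trans α-methylene lactone; the tertiary alcohol cannot react.

Step 25
Reactants: 34 (7S,8R,10R)-4-hydroxy-2-oxoguaia-1(5),11(13)-dien-12,8-olide
Product: 35 (2S,7S,8R,10R)-2,4-dihydroxyguaia-1(5),11(13)-dien-12,8-olide
Conditions: (R)-2-methyl-CBS-oxazaborolidine (20 mol %), catecholborane, toluene, −78 °C
Reagents that add atoms: none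
Why: Corey–Bakshi–Shibata reduction of a cyclic enone with the alkene-bearing C1 side as the large group; the (R)-catalyst should give the 2S carbinol. This agrees with the substrate bias (hydride anti to the pseudo-axial C10 methyl), and at −78 °C catecholborane leaves the methylene lactone alone.

Step 26
Reactants: 35 (2S,7S,8R,10R)-2,4-dihydroxyguaia-1(5),11(13)-dien-12,8-olide
Product: 36 (2S,7S,8R,10R)-2-acetoxy-4-hydroxyguaia-1(5),11(13)-dien-12,8-olide
Conditions: Ac2O, pyridine, DMAP (cat.), CH2Cl2, 0 °C
Reagents that add atoms: acetic anhydride, CC(=O)OC(C)=O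
Why: Acylation of the secondary allylic alcohol under basic conditions; the tertiary C4 alcohol is not acylated and is not ionised.

Step 27
Reactants: 36 (2S,7S,8R,10R)-2-acetoxy-4-hydroxyguaia-1(5),11(13)-dien-12,8-olide
Product: 37 (2S,7S,8R,10R)-2-acetoxyguaia-1(5),3,11(13)-trien-12,8-olide
Conditions: Burgess reagent (MeO2CN−SO2N+Et3), benzene, 25 °C; cold filtration, used at once
Reagents that add atoms: none
Why: Syn-elimination of the tertiary allylic sulfamate (Burgess dehydration) toward the ring hydrogen on C3, giving the endocyclic cyclopentadiene. The C2 acetate does not ionise because the cation would be a cyclopentadienyl cation, and C2 is untouched.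

Step 28
Reactants: 22 (1S,4R,7S,8S,10S)-1-hydroxyeudesma-5,11(13)-dien-12,8-olide; 37 (2S,7S,8R,10R)-2-acetoxyguaia-1(5),3,11(13)-trien-12,8-olide
Product: 38 target
Conditions: toluene (2 M), BHT, 25 to 40 °C, dark
Reagents that add atoms: none
Why: Thermal Diels–Alder reaction of a cyclopentadiene with an α-methylene-γ-lactone. Sterics should join the open diene terminus C3 to the fully substituted C11′ and the substituted C1 to the C13′ methylene, with the lactone carbonyl endo. The dienophile reacts on its convex face (syn to H7′) and meets the diene face opposite the C10 methyl and the C2 acetoxy group, which sets C1, C3 and C11′ and leaves the acetoxy group syn to C4=C5.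

## Compound list

1 | [4-(benzyloxy)-2-methylphenyl]boronic acid | Cc1cc(OCc2ccccc2)ccc1B(O)O | starting material
2 | ethyl (E)-but-2-enoate | C/C=C/C(=O)OCC | starting material
3 | ethyl (3R)-3-[4-(benzyloxy)-2-methylphenyl]butanoate | CCOC(=O)C[C@@H](C)c1ccc(OCc2ccccc2)cc1C | intermediate
4 | (3R)-3-[4-(benzyloxy)-2-methylphenyl]butanal | O=CC[C@@H](C)c1ccc(OCc2ccccc2)cc1C | intermediate
5 | 4-(benzyloxy)-2-methyl-1-[(2R)-pent-4-en-2-yl]benzene | C=CC[C@@H](C)c1ccc(OCc2ccccc2)cc1C | intermediate
6 | 9-{(4R)-4-[4-(benzyloxy)-2-methylphenyl]pentyl}-9-borabicyclo[3.3.1]nonane | C[C@H](CCCB1C2CCCC1CCC2)c1ccc(OCc3ccccc3)cc1C | intermediate (not isolated)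
7 | (4R)-4-[4-(benzyloxy)-2-methylphenyl]pentan-1-ol | OCCC[C@@H](C)c1ccc(OCc2ccccc2)cc1C | intermediate
8 | 4-[(2R)-5-hydroxypentan-2-yl]-3-methylphenol | OCCC[C@@H](C)c1ccc(O)cc1C | intermediate
9 | (5R,6S)-5,7-dimethyl-1-oxaspiro[5.5]undeca-7,10-dien-9-one | O=C1C=C[C@]2(OCCC[C@H]2C)C(C)=C1 | intermediate
10 | (5R,6R,11S)-11-[dimethyl(phenyl)silyl]-5,7-dimethyl-1-oxaspiro[5.5]undec-7-en-9-one | O=C1C[C@H]([Si](C)(C)c3ccccc3)[C@]2(OCCC[C@H]2C)C(C)=C1 | intermediate
11 | (5S)-5-[dimethyl(phenyl)silyl]-4-[(2R)-5-hydroxypentan-2-yl]-3-methylcyclohex-3-en-1-one | OCCC[C@@H](C)C1=C(C)CC(=O)C[C@@H]1[Si](C)(C)c1ccccc1 | intermediate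
12 | (4R)-4-{(6S)-6-[dimethyl(phenyl)silyl]-2-methyl-4-oxocyclohex-1-en-1-yl}pentanal (C6′ allylsilane with tethered C1′ aldehyde) | O=CCC[C@@H](C)C1=C(C)CC(=O)C[C@@H]1[Si](C)(C)c1ccccc1 | intermediate
13 | (1S,4R,10S)-1-hydroxyeudesm-5-en-8-one | O=C1C[C@@]2(C)C(=CC1)[C@H](C)CC[C@@H]2O | intermediate
14 | (1S,4R,10S)-1-[(tert-butyldimethylsilyl)oxy]eudesm-5-en-8-one | O=C1C[C@@]2(C)C(=CC1)[C@H](C)CC[C@@H]2O[Si](C)(C)C(C)(C)C | intermediate
15 | ethyl (1S,4R,7S,10S)-1-[(tert-butyldimethylsilyl)oxy]-8-oxo-13-noreudesm-5-en-12-oate | O=C1C[C@@]2(C)C(=C[C@@H]1CC(=O)OCC)[C@H](C)CC[C@@H]2O[Si](C)(C)C(C)(C)C | intermediate (not isolated)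
16 | ethyl (1S,4R,7R,10S)-1-[(tert-butyldimethylsilyl)oxy]-8-oxo-13-noreudesm-5-en-12-oate | O=C1C[C@@]2(C)C(=C[C@H]1CC(=O)OCC)[C@H](C)CC[C@@H]2O[Si](C)(C)C(C)(C)C | intermediate
17 | ethyl (1S,4R,7R,8S,10S)-1-[(tert-butyldimethylsilyl)oxy]-8-hydroxy-13-noreudesm-5-en-12-oate | O[C@H]1C[C@@]2(C)C(=C[C@H]1CC(=O)OCC)[C@H](C)CC[C@@H]2O[Si](C)(C)C(C)(C)C | intermediate (not isolated)
18 | (1S,4R,7R,8S,10S)-1-[(tert-butyldimethylsilyl)oxy]-13-noreudesm-5-en-12,8-olide | C1C(=O)O[C@H]2C[C@@]3(C)C(=C[C@@H]12)[C@H](C)CC[C@@H]3O[Si](C)(C)C(C)(C)C | intermediate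
19 | (1S,4R,7S,8S,10S,11R)-13-(dimethylamino)-1-[(tert-butyldimethylsilyl)oxy]eudesm-5-en-12,8-olide | CN(C)C[C@@H]1C(=O)O[C@H]2C[C@@]3(C)C(=C[C@@H]12)[C@H](C)CC[C@@H]3O[Si](C)(C)C(C)(C)C | intermediate
20 | N-methyl ammonium iodide of 19 | C[N+](C)(C)C[C@@H]1C(=O)O[C@H]2C[C@@]3(C)C(=C[C@@H]12)[C@H](C)CC[C@@H]3O[Si](C)(C)C(C)(C)C.[I-] | intermediate (not isolated)
21 | (1S,4R,7S,8S,10S)-1-[(tert-butyldimethylsilyl)oxy]eudesma-5,11(13)-dien-12,8-olide | C=C1C(=O)O[C@H]2C[C@@]3(C)C(=C[C@@H]12)[C@H](C)CC[C@@H]3O[Si](C)(C)C(C)(C)C | intermediate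
22 | (1S,4R,7S,8S,10S)-1-hydroxyeudesma-5,11(13)-dien-12,8-olide | C=C1C(=O)O[C@H]2C[C@@]3(C)C(=C[C@@H]12)[C@H](C)CC[C@@H]3O | intermediate
23 | cyclopentane-1,3-dione | O=C1CCC(=O)C1 | starting material
24 | (E)-but-2-enal | C/C=C/C=O | starting material
25 | (4R)-2-hydroxy-4-methyl-3,4,6,7-tetrahydrocyclopenta[b]pyran-5(2H)-one (anomers) | OC1C[C@@H](C)C2=C(O1)CCC2=O | intermediate (not isolated)
26 | (4R)-2-methoxy-4-methyl-3,4,6,7-tetrahydrocyclopenta[b]pyran-5(2H)-one (anomers) | COC1C[C@@H](C)C2=C(O1)CCC2=O | intermediate
27 | (4R)-2-methoxy-4,6-dimethyl-3,4,6,7-tetrahydrocyclopenta[b]pyran-5(2H)-one (epimers at C2, C6) | COC1C[C@@H](C)C2=C(O1)CC(C)C2=O | intermediate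
28 | (4R)-6-hydroxy-2-methoxy-4,6-dimethyl-3,4,6,7-tetrahydrocyclopenta[b]pyran-5(2H)-one (epimers at C2, C6) | COC1C[C@@H](C)C2=C(O1)CC(C)(O)C2=O | intermediate
29 | (4R)-2-methoxy-4,6-dimethyl-5-(prop-2-en-1-yl)-2,3,4,5,6,7-hexahydrocyclopenta[b]pyran-5,6-diol | COC1C[C@@H](C)C2=C(O1)CC(C)(O)C2(O)CC=C | intermediate (not isolated)
30 | 4-hydroxy-4-methyl-2-[(2R)-4-oxobutan-2-yl]-3-(prop-2-en-1-yl)cyclopent-2-en-1-one (C4 epimers) | O=CC[C@@H](C)C1=C(CC=C)C(C)(O)CC1=O | intermediate
31 | 4-hydroxy-4-methyl-3-(3-methylbut-2-en-1-yl)-2-[(2R)-4-oxobutan-2-yl]cyclopent-2-en-1-one (C4 epimers) | O=CC[C@@H](C)C1=C(CC=C(C)C)C(C)(O)CC1=O | intermediate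
32 | (7S,8R,10R)-4,8-dihydroxyguaia-1(5),11(13)-dien-2-one (C4 epimers) | C=C(C)[C@H]1[C@H](O)C[C@@H](C)C2=C(C1)C(C)(O)CC2=O | intermediate
33 | (7S,8R,10R)-4,8,12-trihydroxyguaia-1(5),11(13)-dien-2-one (C4 epimers) | OCC(=C)[C@H]1[C@H](O)C[C@@H](C)C2=C(C1)C(C)(O)CC2=O | intermediate
34 | (7S,8R,10R)-4-hydroxy-2-oxoguaia-1(5),11(13)-dien-12,8-olide (C4 epimers) | C=C1C(=O)O[C@@H]2C[C@@H](C)C3=C(C[C@@H]12)C(C)(O)CC3=O | intermediate
35 | (2S,7S,8R,10R)-2,4-dihydroxyguaia-1(5),11(13)-dien-12,8-olide (C4 epimers) | C=C1C(=O)O[C@@H]2C[C@@H](C)C3=C(C[C@@H]12)C(C)(O)C[C@@H]3O | intermediate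
36 | (2S,7S,8R,10R)-2-acetoxy-4-hydroxyguaia-1(5),11(13)-dien-12,8-olide (C4 epimers) | C=C1C(=O)O[C@@H]2C[C@@H](C)C3=C(C[C@@H]12)C(C)(O)C[C@@H]3OC(C)=O | intermediate
37 | (2S,7S,8R,10R)-2-acetoxyguaia-1(5),3,11(13)-trien-12,8-olide | C=C1C(=O)O[C@@H]2C[C@@H](C)C3=C(C[C@@H]12)C(C)=C[C@@H]3OC(C)=O | intermediate
38 | target | C=C1C(=O)O[C@@H]2C[C@@H](C)[C@]34C[C@]5(C(=O)O[C@H]6C[C@@]7(C)C(=C[C@H]65)[C@H](C)CC[C@@H]7O)[C@H](C(C)=C3C[C@@H]12)[C@@H]4OC(C)=O | target

## Step count and least certain steps

Total: 28 steps. Longest linear sequence: 17 steps (steps 1–16 and 28). The second branch is 11 steps (17–27) before the union.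

**Step 10 (key step).** The Lewis acid may protodesilylate the allylsilane or move the β,γ-alkene into conjugation with the free C8′ ketone before ring closure. Closure may also be slow, because the chair puts the C4′ methyl axial on the silicon face. Fallback: the ketone is removed before the cyclisation. From 11, NaBH4 should give (5S)-5-[dimethyl(phenyl)silyl]-4-[(2R)-5-hydroxypentan-2-yl]-3-methylcyclohex-3-en-1-ol F1. TEMPO/PhI(OAc)2 should oxidise only its primary alcohol, to the hydroxy aldehyde F2. BF3·OEt2 should cyclise F2 (no enolisable ketone present) to (1S,4R,10S)-eudesm-5-ene-1,8-diol F3. Oxidation of the unhindered C8′ carbinol of F3 (TEMPO, PhI(OAc)2; the C1′ carbinol is neopentylic) returns to 13.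

**Step 6.** The oxidation may go through benzylic hydrogen loss to a quinone methide instead of ipso capture, or the ether oxygen may add with poor facial discrimination; spiroethers of this ring size are less well precedented than spirolactones. Fallback: a carboxylic acid is used as the ipso nucleophile, which also gives a better leaving group for the later reductive cleavage.
- From 7, TEMPO/PhI(OAc)2 in wet MeCN should give (4R)-4-[4-(benzyloxy)-2-methylphenyl]pentanoic acid F4.
- Hydrogenolysis gives (4R)-4-(4-hydroxy-2-methylphenyl)pentanoic acid F5.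
- PhI(OAc)2 gives the spirolactone (5R,6S)-5,7-dimethyl-1-oxaspiro[5.5]undeca-7,10-diene-2,9-dione F6.
- Copper-catalysed silylation gives its (5R,6R,11S)-11-silyl derivative F7.
- SmI2 opens F7 to (4R)-4-{(6S)-6-[dimethyl(phenyl)silyl]-2-methyl-4-oxocyclohex-1-en-1-yl}pentanoic acid F8.
- BH3·SMe2 at low temperature reduces the acid in preference to the ketone and returns to 11.

**Step 22.** The seven-membered ene closure may take the other diastereofacial course at C8, or the cationic intermediate may eliminate or be trapped by the tertiary hydroxyl.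

**Step 27.** Elimination may run toward the C15 methyl, or the diene may rearrange by 1,5-hydrogen shift to an enol acetate during isolation. Fallback: the diene is never isolated. Alcohol 36 and dienophile 22 are warmed together with catalytic pyridinium p-toluenesulfonate and molecular sieves. The tertiary allylic alcohol then ionises and loses the C3 proton in the presence of the trap, and the cyclopentadiene is consumed as it forms, arriving directly at 38. Isomeric dienes that are not cisoid do not react.

**Step 28.** The dienophile may attack syn to the acetoxy group (the electronic preference of 5-oxygenated cyclopentadienes), the exo or the regioisomeric adduct may form, or isomerisation and dimerisation of 37 may outrun a slow thermal cycloaddition. Fallback: the lactone is activated and the alcohol kept protected. The silyl ether 21 and 37 are combined with Et2AlCl at −60 °C, where the hydrogen shift is frozen and steric discrimination of the diene faces is greatest. This should give the C1′ tert-butyldimethylsilyl ether of the target, F9, and HF·pyridine then returns to 38.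

## Further compounds

F1 | step 10 | (5S)-5-[dimethyl(phenyl)silyl]-4-[(2R)-5-hydroxypentan-2-yl]-3-methylcyclohex-3-en-1-ol (C1 epimers) | OCCC[C@@H](C)C1=C(C)CC(O)C[C@@H]1[Si](C)(C)c1ccccc1
F2 | step 10 | (4R)-4-{(6S)-6-[dimethyl(phenyl)silyl]-4-hydroxy-2-methylcyclohex-1-en-1-yl}pentanal (carbinol epimers) | O=CCC[C@@H](C)C1=C(C)CC(O)C[C@@H]1[Si](C)(C)c1ccccc1
F3 | step 10 | (1S,4R,10S)-eudesm-5-ene-1,8-diol (C8 epimers) | OC1C[C@@]2(C)C(=CC1)[C@H](C)CC[C@@H]2O
F4 | step 6 | (4R)-4-[4-(benzyloxy)-2-methylphenyl]pentanoic acid | OC(=O)CC[C@@H](C)c1ccc(OCc2ccccc2)cc1C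
F5 | step 6 | (4R)-4-(4-hydroxy-2-methylphenyl)pentanoic acid | OC(=O)CC[C@@H](C)c1ccc(O)cc1C
F6 | step 6 | (5R,6S)-5,7-dimethyl-1-oxaspiro[5.5]undeca-7,10-diene-2,9-dione | O=C1C=C[C@]2(OC(=O)CC[C@H]2C)C(C)=C1
F7 | step 6 | (5R,6R,11S)-11-[dimethyl(phenyl)silyl]-5,7-dimethyl-1-oxaspiro[5.5]undec-7-ene-2,9-dione | O=C1C[C@H]([Si](C)(C)c3ccccc3)[C@]2(OC(=O)CC[C@H]2C)C(C)=C1
F8 | step 6 | (4R)-4-{(6S)-6-[dimethyl(phenyl)silyl]-2-methyl-4-oxocyclohex-1-en-1-yl}pentanoic acid | OC(=O)CC[C@@H](C)C1=C(C)CC(=O)C[C@@H]1[Si](C)(C)c1ccccc1
F0 | step 27 | none | none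
F9 | step 28 | C1′ tert-butyldimethylsilyl ether of the target | C=C1C(=O)O[C@@H]2C[C@@H](C)[C@]34C[C@]5(C(=O)O[C@H]6C[C@@]7(C)C(=C[C@H]65)[C@H](C)CC[C@@H]7O[Si](C)(C)C(C)(C)C)[C@H](C(C)=C3C[C@@H]12)[C@@H]4OC(C)=O
A1 | alternative 1 | guaia-1(10),5,11(13)-trien-12,8-olide | C=C1C(=O)O[C@@H]2CC(C)=C3CC[C@@H](C)C3=C[C@@H]12
A2 | alternative 2 | 13-nor-2-oxoguai-1(5)-en-12,8-olide | C1C(=O)O[C@@H]2C[C@@H](C)C3=C(C[C@@H]12)[C@H](C)CC3=O
A3 | alternative 3 | 13-nor guaiane–eudesmane norbornene adduct with C2 methyl ester syn to C4=C5 and C1′ silyl ether | C1C(=O)O[C@@H]2C[C@@H](C)[C@]34C[C@]5(C(=O)O[C@H]6C[C@@]7(C)C(=C[C@H]65)[C@H](C)CC[C@@H]7O[Si](C)(C)C(C)(C)C)[C@H](C(C)=C3C[C@@H]12)[C@@H]4C(=O)OC
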